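## Analysis of the target

The target 19 is a 9,9'-epoxylignan-7,7'-diol: a single oxolane ring (O, C9, C8, C8', C9') whose carbons C8 and C8' each carry a hydroxy(4-hydroxy-3-methoxyphenyl)methyl group (C7–OH and C7'–OH). It has four stereocentres, (7S,7'S,8R,8'R), and a twofold axis through the ring oxygen and the midpoint of C8–C8'. Only two relationships are therefore independent: the ring substituents are trans, and in each half the C7 hydroxyl and the C8–C8' bond are syn when the chain aryl–C7–C8–C9 is drawn as a zigzag. The sensitive groups are the two 4-hydroxybenzylic alcohols, which ionise under acid (or, as phenoxides, lose the benzylic oxygen) to quinone-methide-like species, so that C7 can epimerise or be captured by another hydroxyl. The benzylic C7–O bonds can also be hydrogenolysed and the free phenols are easily oxidised. The synthesis is hard for two reasons: the open-chain carbinol centres must be correlated with the ring centres, and in any 7,7',9,9'-tetraol the wanted 9-O-9' closure competes with closure of O7 onto C9', which also gives a five-membered ether. The strategy rests on the 1,3-relationship of O7 and O9 across the methine C8 in each half (O7–C7–C8–C9–O9). C8 can then be made by adding hydrogen to C8 and silicon (later oxygen) to C9 of a C8=C9 methylene group, both delivered from a silicon atom bound to O7. Because the halves are identical, C8–C8' becomes the central bond of a 2,3-disubstituted buta-1,3-diene and only the two carbinol centres have to be set independently.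

## Retrosynthetic reasoning

**Protecting groups.** 19 is traced back to its bis(benzyl ether) 18, and 18 to 17, in which O7 and O7' carry tert-butyldimethylsilyl groups. No skeletal bond is cut. The order is chosen so that a free phenol and basic desilylation never meet, and so that the last step is neutral.

**Ring ether.** One C9–O bond of the oxolane in 17 is cut, which gives the 1,4-diol 16. This bond is chosen because C9 and C9' are not stereocentres and the forward closure is a displacement at a primary carbon by a primary alcohol; cutting C8–C9 or C8–C8' would break bonds at stereocentres. The forward step must close 9-O-9' and not 7-O-9', so O7 and O7' must be masked while O9 and O9' are free. 16 therefore comes from the tetrasilyl ether 15 by selective loss of the two primary silyl groups, and 15 from the tetraol 14.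

**C9–O to C9–Si.** Each 1,3-diol unit of 14 (O7–C7–C8–C9–O9) is the oxidation product of a 1,2-oxasilolane, so 14 is traced back to the bis(oxasilolane) 13. The oxidation replaces silicon on C9 by oxygen with retention and touches no stereocentre. What is gained is that O7 and C9 of each half are now joined through one silicon atom.

**Key disconnection.** In each ring of 13 the C9–Si and C8–H bonds are cut, which leads to the bis(hydrodimethylsilyl) ether 11 of a dienediol. This removes both ring stereocentres at once and leaves C7 and C7' as the only stereocentres. The forward reaction must add Si–H across each C8=C9 methylene within its own half (not 1,4 across the diene) and must deliver hydrogen to C8 on the face that gives the 7,8-syn relationship, twice.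

**Tether.** The Si–O bonds of 11 are cut to the dienediol 9 and the disilazane 10; the forward step is a neutral silylation.

**Methylene groups.** Both C8=C9 double bonds of 9 are cut back to the triple bond of the alkyne diol 7, the two CH2 carbons coming from 8. This turns a cross-conjugated diene into a linear alkyne whose carbinol centres can be made by carbonyl addition. The forward ene–yne metathesis must leave the two carbinols untouched.

**Carbinol centres.** The C7'–C8' bond of 7 is cut to aldehyde 1 and the terminal alkynol 5 (as its zinc derivative 6); 5 comes from 4 by loss of the silyl group, and the C7–C8 bond of 4 is cut to 1 and alkyne 2 (as its zinc derivative 3). Both centres are set by the same catalyst-controlled alkynylation of the same aldehyde, so the whole skeleton comes from 1 (twice), 2, 8 and 10.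

## Alternatives that were turned down

**Alternative 1:** The oxolane is cut at C8–C9 and C8'–C9', which leaves a three-atom C–O–C dipole (the unsubstituted carbonyl ylide A3) and an (E)-alkene that carries C7 and C7' as acyl groups, the fumaric diamide A1 of two bornane-10,2-sultam units. In the forward step, fluoride-induced desilylation of the chloromethyl silylmethyl ether A2 generates A3, which adds across A1 to give the cycloadduct A4.
- For it: one step builds the ring, two C–C bonds and both ring stereocentres. The trans relationship follows from suprafacial addition to an E-alkene and the absolute sense from the auxiliaries. On ring construction and on step count this is stronger than the chosen route, which needs twelve steps and closes the ring late by an ordinary etherification.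
- Against it: in A4, C7 and C7' are at the carboxylic acid level. Each acyl sultam must be turned into an aryl ketone and then reduced, and the only control element for the two new carbinol centres is the neighbouring ring carbon. That is open-chain 1,2-induction on an aryl ketone, for which steric and chelation models (the ring oxygen is within reach) point to opposite faces, so up to three diastereomers can form. The ylide A3 is also unstabilised and short-lived, and the facial bias of N-enoyl sultams is most dependable under Lewis acid chelation, which fluoride conditions do not allow.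
- Comparison: the chosen strategy reverses the order of events. The carbinol centres are set first under catalyst control and the ring centres second through a cyclic transition state.

**Alternative 2:** The C7–C8 and C7'–C8' bonds are cut. The ring with both C8 centres is taken from the chiral pool as A5, a trans-3,4-bis(benzyloxy)oxolane of the L-threitol series, in which the future C7 carbons are the benzylic CH2 groups. In the forward step, twofold benzylic lithiation with excess alkyllithium and a [1,2]-shift of each ring carbon from oxygen to the carbanion carbon gives A6, the bis(silyl ether) of 19.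
- For it: it is the shortest plan. It needs no catalyst, no resolution and no ring closure, and the C7 oxygens are in place from the start. On step count and on the ring-closure problem it is clearly stronger.
- Against it: the [1,2]-Wittig rearrangement runs through homolysis and recombination of a radical pair. Configuration at the migrating secondary carbon is retained only in part, and the configuration at the carbanion carbon (C7) is fixed during recombination without a dependable bias. With four centres decided in one flask a diastereomer mixture must be expected. The second shift also has to occur next to an alkoxide, the electron-rich rings lower the benzylic acidity, and ring deprotonation with loss of benzyloxide competes.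
- Comparison: the chosen route is about three times as long, but every stereocentre is formed in a step with a defined transition state.

**Alternative 3:** On one half the C8–C9 and C7–O bonds are cut; the other half is carried complete in the methoxymethyl ether A7, which holds the C7=C8 styrene. In the forward step acid ionises the acetal of A7, the oxocarbenium carbon (the future C9) is attacked by styrene carbon C8 with closure of the oxolane, and the benzylic cation at C7 is captured by the acid anion to give A8.
- For it: ring, C8 and the C7–O bond arise together, and O9 is never a free hydroxyl, so the O7/O9 differentiation that costs the chosen route three steps is not needed. On that point it is stronger.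
- Against it: C7 is set by capture of a planar benzylic cation by a weak external nucleophile, guided only by the adjacent C8, and the capture can reverse; proton loss from C8 and oxonia-Cope scrambling compete. A7 must already hold C7' and C8' in defined form, which needs its own asymmetric steps. The symmetry of 19 is not used, and deactivating sulfonates have to be put on and taken off.
- Comparison: the chosen strategy uses the twofold symmetry throughout, so each operation is done on both halves in one flask and the two stereo-determining events reinforce each other.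

Key step: step 6

Assumption: the zinc–ProPhenol alkynylation is taken to add the alkynyl group to the Si face of aldehyde 1 with the (S,S)-ligand; if the sense is the opposite for this aldehyde, the (R,R)-ligand is used in steps 1 and 3 and nothing else changes.

## Route

**Step 1**
Reactants: 1 4-(benzyloxy)-3-methoxybenzaldehyde; 2 ethynyltrimethylsilane
Product: 4 (R)-1-[4-(benzyloxy)-3-methoxyphenyl]-3-(trimethylsilyl)prop-2-yn-1-ol, via methyl[(trimethylsilyl)ethynyl]zinc 3 (not isolated)
Conditions: 2 (3 equiv), ZnMe2 (3 equiv), (S,S)-ProPhenol (10 mol%), Ph3P=O (20 mol%), toluene, rt; then 1, 4 °C; aq. NH4Cl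
Reagents that add atoms: none
Why: Catalytic asymmetric alkynylation of an aromatic aldehyde (zinc–ProPhenol alkynylation): the dinuclear zinc complex of the ligand binds 1 and the alkynylzinc 3 and delivers the alkynyl group to the Si face, which sets C7 as (R); aryl aldehydes and silylacetylenes are standard partners.

**Step 2**
Reactants: 4 (R)-1-[4-(benzyloxy)-3-methoxyphenyl]-3-(trimethylsilyl)prop-2-yn-1-ol
Product: 5 (S)-1-[4-(benzyloxy)-3-methoxyphenyl]prop-2-yn-1-ol
Conditions: K2CO3 (0.2 equiv), MeOH, rt
Reagents that add atoms: none
Why: Base-catalysed methanolysis of the alkynyl C–Si bond (protodesilylation); the carbinol centre is not touched, and the descriptor changes from R to S only because ethynyl ranks below aryl.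

**Step 3**
Reactants: 5 (S)-1-[4-(benzyloxy)-3-methoxyphenyl]prop-2-yn-1-ol; 1 4-(benzyloxy)-3-methoxybenzaldehyde
Product: 7 (1R,4R)-1,4-bis[4-(benzyloxy)-3-methoxyphenyl]but-2-yne-1,4-diol, via bis(methylzinc) alkoxide-alkynylide 6 (not isolated)
Conditions: ZnMe2 (3.5 equiv), (S,S)-ProPhenol (20 mol%), Ph3P=O (40 mol%), toluene, 0 °C → rt; then 1 (1.5 equiv), 4 °C; aq. NH4Cl
Reagents that add atoms: none
Why: Second zinc–ProPhenol alkynylation, again on the Si face of 1 under catalyst control, sets C7' as (R); the hydroxyl of 5 is carried as a methylzinc alkoxide, the same kind of species as the product alkoxide that builds up in every such reaction. Since the same catalyst sets both centres, the minor enantiomer of 5 should end up mainly in the meso (1R,4S) diastereomer, which is removed here or at 9, so that the twofold-symmetric diol is enriched further.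

**Step 4**
Reactants: 7 (1R,4R)-1,4-bis[4-(benzyloxy)-3-methoxyphenyl]but-2-yne-1,4-diol; 8 ethylene
Product: 9 (1R,4R)-1,4-bis[4-(benzyloxy)-3-methoxyphenyl]-2,3-dimethylidenebutane-1,4-diol
Conditions: 8 (4 bar), second-generation Grubbs catalyst RuCl2(=CHPh)(PCy3)(H2IMes) (10 mol%), toluene, 70 °C
Reagents that add atoms: none
Why: Ethylene–alkyne cross-metathesis (ene–yne metathesis): the ruthenium methylidene adds across the triple bond, the vinylcarbene formed is turned over by ethylene, and the internal alkyne becomes a 2,3-disubstituted buta-1,3-diene with both carbinol centres untouched. Internal alkynes with propargylic oxygen are the established substrates, and the second-generation catalyst tolerates free hydroxyls.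

**Step 5**
Reactants: 9 (1R,4R)-1,4-bis[4-(benzyloxy)-3-methoxyphenyl]-2,3-dimethylidenebutane-1,4-diol; 10 1,1,3,3-tetramethyldisilazane
Product: 11 (1R,4R)-1,4-bis[4-(benzyloxy)-3-methoxyphenyl]-2,3-dimethylidenebutane-1,4-diyl bis(dimethylsilyl) ether
Conditions: 10 (1.5 equiv), THF, rt → 50 °C; volatiles removed in vacuo, used crude
Reagents that add atoms: none
Why: Silylation of alcohols by a disilazane with loss of ammonia, the usual way to hydrodimethylsilyl ethers; the conditions are neutral, so the acid-labile allylic benzylic alcohols are not ionised.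

**Step 6**
Reactants: 11 (1R,4R)-1,4-bis[4-(benzyloxy)-3-methoxyphenyl]-2,3-dimethylidenebutane-1,4-diyl bis(dimethylsilyl) ether
Product: 13 (4S,4'S,5S,5'S)-5,5'-bis[4-(benzyloxy)-3-methoxyphenyl]-2,2,2',2'-tetramethyl-4,4'-bi(1,2-oxasilolane), via mono-oxasilolane 12 (not isolated)
Conditions: Pt2[(CH2=CHSiMe2)2O]3 (0.5 mol% Pt, zerovalent platinum), toluene (0.05 M), rt → 50 °C
Reagents that add atoms: none
Why: Zerovalent platinum inserts into a Si–H bond, the tethered C8=C9 methylene coordinates, hydride passes to C8 and reductive elimination forms C9–Si (Chalk–Harrod cycle); the two halves react one after the other through 12. The closest known reaction is the platinum-catalysed intramolecular hydrosilylation of hydrodimethylsilyl ethers of 2-substituted allylic alcohols, which gives 1,2-oxasilolanes and, after oxidation, 2,3-syn 1,3-diols. Both rings close in the 5-endo-trig mode, with silicon bonding to the terminal carbon C9 (C9'). C8 is controlled by C7 and C8' by C7': in the cyclic transition state the C7–H bond lies near the alkene plane next to the C8 substituent (least allylic 1,2-strain), the aryl group points to the face away from silicon, and hydrogen reaches C8 on the silicon face, which gives (4S,5S) in each ring, the (7S,8R) arrangement of 19. Each half is steered by its own carbinol and both are (R), so the two events lead to the same twofold-symmetric product. The step needs 1,2- over 1,4-addition to the diene: the five-membered tether reaches only C9 of its own half, whereas 1,4-addition would need a six-membered closure onto C9' through a planar s-cis diene, which the two bulky 2,3-substituents disfavour. Dilution holds back intermolecular addition.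

**Step 7**
Reactants: 13 (4S,4'S,5S,5'S)-5,5'-bis[4-(benzyloxy)-3-methoxyphenyl]-2,2,2',2'-tetramethyl-4,4'-bi(1,2-oxasilolane)
Product: 14 (1S,2R,3R,4S)-1,4-bis[4-(benzyloxy)-3-methoxyphenyl]-2,3-bis(hydroxymethyl)butane-1,4-diol
Conditions: 30% aq. H2O2, KF, KHCO3, THF/MeOH (1:1), rt → 40 °C
Reagents that add atoms: hydrogen peroxide, OO
Why: Tamao oxidation: the activated silicon takes up hydroperoxide, C9 migrates from silicon to oxygen with retention, and hydrolysis of the Si–O bonds frees all four hydroxyls. No stereocentre is touched (the descriptors change only formally) and benzyl ethers are inert.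

**Step 8**
Reactants: 14 (1S,2R,3R,4S)-1,4-bis[4-(benzyloxy)-3-methoxyphenyl]-2,3-bis(hydroxymethyl)butane-1,4-diol
Product: 15 (1S,2R,3R,4S)-1,4-bis[4-(benzyloxy)-3-methoxyphenyl]-1,4-bis(tert-butyldimethylsilyloxy)-2,3-bis[(tert-butyldimethylsilyloxy)methyl]butane
Conditions: TBSOTf (5 equiv), 2,6-lutidine (8 equiv), CH2Cl2, −20 °C → rt
Reagents that add atoms: tert-butyldimethylsilyl trifluoromethanesulfonate, CC(C)(C)[Si](C)(C)OS(=O)(=O)C(F)(F)F
Why: Exhaustive silylation with a silyl triflate and a hindered base, which also reaches the hindered benzylic secondary hydroxyls; it masks O7 and O7' before the ring is closed.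

**Step 9**
Reactants: 15 (1S,2R,3R,4S)-1,4-bis[4-(benzyloxy)-3-methoxyphenyl]-1,4-bis(tert-butyldimethylsilyloxy)-2,3-bis[(tert-butyldimethylsilyloxy)methyl]butane
Product: 16 (2R,3R)-2,3-bis{(S)-[4-(benzyloxy)-3-methoxyphenyl](tert-butyldimethylsilyloxy)methyl}butane-1,4-diol
Conditions: HF·pyridine, pyridine, THF, 0 °C
Reagents that add atoms: none
Why: Selective cleavage of primary over secondary tert-butyldimethylsilyl ethers with buffered HF·pyridine, a steric rate difference that should be large here because the O7 silyl ethers sit between an aryl group and a branched carbon; buffering avoids benzylic ionisation.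

**Step 10**
Reactants: 16 (2R,3R)-2,3-bis{(S)-[4-(benzyloxy)-3-methoxyphenyl](tert-butyldimethylsilyloxy)methyl}butane-1,4-diol
Product: 17 (3R,4R)-3,4-bis{(S)-[4-(benzyloxy)-3-methoxyphenyl](tert-butyldimethylsilyloxy)methyl}oxolane
Conditions: PPh3, DIAD, THF, 0 °C → rt
Reagents that add atoms: none
Why: Mitsunobu cyclodehydration of a 1,4-diol: one primary hydroxyl is activated as the alkoxyphosphonium ion and displaced by the other in a 5-exo-tet SN2 closure. Only the 9-O-9' oxolane can form because O7 and O7' are silylated, no free alkoxide is present (so no silyl migration), and no stereocentre takes part.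

**Step 11**
Reactants: 17 (3R,4R)-3,4-bis{(S)-[4-(benzyloxy)-3-methoxyphenyl](tert-butyldimethylsilyloxy)methyl}oxolane
Product: 18 (S,S)-[(3R,4R)-oxolane-3,4-diyl]bis{[4-(benzyloxy)-3-methoxyphenyl]methanol}
Conditions: Bu4NF, THF, rt
Reagents that add atoms: none
Why: Fluoride cleavage of the two secondary silyl ethers, done while the phenols are still benzylated so that no phenoxide (the quinone methide trigger) is present under basic conditions.

**Step 12**
Reactants: 18 (S,S)-[(3R,4R)-oxolane-3,4-diyl]bis{[4-(benzyloxy)-3-methoxyphenyl]methanol}
Product: 19 (S,S)-[(3R,4R)-oxolane-3,4-diyl]bis[(4-hydroxy-3-methoxyphenyl)methanol], that is (7S,7'S,8R,8'R)-9,9'-epoxylignan-4,4',7,7'-tetrol with 3,3'-dimethoxy groups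
Conditions: H2 (1 atm), Pd/C (10%), EtOAc, rt; stopped after two equivalents of H2
Reagents that add atoms: none
Why: Catalytic hydrogenolysis of aryl benzyl ethers under neutral conditions; these cleave much faster than the secondary benzylic C–O bonds, and the neutral work-up (filtration, evaporation) spares the acid-sensitive 4-hydroxybenzylic alcohols.

## Compound list

1 | 4-(benzyloxy)-3-methoxybenzaldehyde | COc1cc(C=O)ccc1OCc1ccccc1 | starting material
2 | ethynyltrimethylsilane | C#C[Si](C)(C)C | starting material
3 | methyl[(trimethylsilyl)ethynyl]zinc | C[Zn]C#C[Si](C)(C)C | intermediate (not isolated)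
4 | (R)-1-[4-(benzyloxy)-3-methoxyphenyl]-3-(trimethylsilyl)prop-2-yn-1-ol | COc1cc([C@@H](O)C#C[Si](C)(C)C)ccc1OCc1ccccc1 | intermediate
5 | (S)-1-[4-(benzyloxy)-3-methoxyphenyl]prop-2-yn-1-ol | COc1cc([C@@H](O)C#C)ccc1OCc1ccccc1 | intermediate
6 | bis(methylzinc) alkoxide-alkynylide of 5 (same configuration) | COc1cc([C@@H](O[Zn]C)C#C[Zn]C)ccc1OCc1ccccc1 | intermediate (not isolated)
7 | (1R,4R)-1,4-bis[4-(benzyloxy)-3-methoxyphenyl]but-2-yne-1,4-diol | COc1cc([C@@H](O)C#C[C@H](O)c2ccc(OCc3ccccc3)c(OC)c2)ccc1OCc1ccccc1 | intermediate
8 | ethylene | C=C | starting material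
9 | (1R,4R)-1,4-bis[4-(benzyloxy)-3-methoxyphenyl]-2,3-dimethylidenebutane-1,4-diol | COc1cc([C@@H](O)C(=C)C(=C)[C@H](O)c2ccc(OCc3ccccc3)c(OC)c2)ccc1OCc1ccccc1 | intermediate
10 | 1,1,3,3-tetramethyldisilazane | C[SiH](C)N[SiH](C)C | starting material
11 | (1R,4R)-1,4-bis[4-(benzyloxy)-3-methoxyphenyl]-2,3-dimethylidenebutane-1,4-diyl bis(dimethylsilyl) ether | COc1cc([C@@H](O[SiH](C)C)C(=C)C(=C)[C@H](O[SiH](C)C)c2ccc(OCc3ccccc3)c(OC)c2)ccc1OCc1ccccc1 | intermediate
12 | (S)-1-[4-(benzyloxy)-3-methoxyphenyl]-2-{(4S,5S)-5-[4-(benzyloxy)-3-methoxyphenyl]-2,2-dimethyl-1,2-oxasilolan-4-yl}prop-2-en-1-yl dimethylsilyl ether (first ring closed) | COc1cc([C@H]2O[Si](C)(C)C[C@H]2C(=C)[C@H](O[SiH](C)C)c2ccc(OCc3ccccc3)c(OC)c2)ccc1OCc1ccccc1 | intermediate (not isolated)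
13 | (4S,4'S,5S,5'S)-5,5'-bis[4-(benzyloxy)-3-methoxyphenyl]-2,2,2',2'-tetramethyl-4,4'-bi(1,2-oxasilolane) | COc1cc([C@H]2O[Si](C)(C)C[C@H]2[C@@H]3C[Si](C)(C)O[C@@H]3c4ccc(OCc5ccccc5)c(OC)c4)ccc1OCc6ccccc6 | intermediate
14 | (1S,2R,3R,4S)-1,4-bis[4-(benzyloxy)-3-methoxyphenyl]-2,3-bis(hydroxymethyl)butane-1,4-diol | COc1cc([C@@H](O)[C@@H](CO)[C@H](CO)[C@H](O)c2ccc(OCc3ccccc3)c(OC)c2)ccc1OCc1ccccc1 | intermediate
15 | tetrakis(tert-butyldimethylsilyl) ether of 14 (1S,2R,3R,4S) | COc1cc([C@@H](O[Si](C)(C)C(C)(C)C)[C@@H](CO[Si](C)(C)C(C)(C)C)[C@H](CO[Si](C)(C)C(C)(C)C)[C@H](O[Si](C)(C)C(C)(C)C)c2ccc(OCc3ccccc3)c(OC)c2)ccc1OCc1ccccc1 | intermediate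
16 | (2R,3R)-2,3-bis{(S)-[4-(benzyloxy)-3-methoxyphenyl](tert-butyldimethylsilyloxy)methyl}butane-1,4-diol | COc1cc([C@@H](O[Si](C)(C)C(C)(C)C)[C@@H](CO)[C@H](CO)[C@H](O[Si](C)(C)C(C)(C)C)c2ccc(OCc3ccccc3)c(OC)c2)ccc1OCc1ccccc1 | intermediate
17 | (3R,4R)-3,4-bis{(S)-[4-(benzyloxy)-3-methoxyphenyl](tert-butyldimethylsilyloxy)methyl}oxolane | COc1cc([C@@H](O[Si](C)(C)C(C)(C)C)[C@H]2COC[C@@H]2[C@H](O[Si](C)(C)C(C)(C)C)c2ccc(OCc3ccccc3)c(OC)c2)ccc1OCc1ccccc1 | intermediate
18 | (S,S)-[(3R,4R)-oxolane-3,4-diyl]bis{[4-(benzyloxy)-3-methoxyphenyl]methanol} | COc1cc([C@@H](O)[C@H]2COC[C@@H]2[C@H](O)c2ccc(OCc3ccccc3)c(OC)c2)ccc1OCc1ccccc1 | intermediate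
19 | (S,S)-[(3R,4R)-oxolane-3,4-diyl]bis[(4-hydroxy-3-methoxyphenyl)methanol] | COc1cc([C@@H](O)[C@H]2COC[C@@H]2[C@H](O)c2ccc(O)c(OC)c2)ccc1O | target

## Step count and least certain steps

Total step count: 12. Longest linear sequence: 12 steps (1 → 19); the route is fully linear, with 1 used twice.

**Step 6 (key step).** The most likely failure is addition in the 1,4-sense across the diene (an allylplatinum intermediate passing silicon to the methylene of the other half). Methylene isomerisation by platinum hydride, or weaker face selectivity in the second closure once C8' carries a bulky ring, are further risks. The fallback sets out from 9 and comes back at 16. 9 is silylated (TBSCl, imidazole, DMF) to the (1R,4R)-bis(tert-butyldimethylsilyl) ether F1. Rhodium-catalysed hydroboration (RhCl(PPh3)3, catecholborane, THF) gives the bis(catecholboronate) F2, which is not isolated and is oxidised (NaOH, H2O2) to 16. The catalysed hydroboration of allylic silyl ethers with a 1,1-disubstituted alkene is syn-selective, the same sense as the hydrosilylation, and this path bypasses steps 5 to 9.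

**Step 4.** The catalyst may stall because the propargylic oxygens chelate ruthenium after alkyne insertion and the alkyne is branched on both sides. Ruthenium hydride formed on decomposition may also isomerise the allylic alcohols of 9 to ketones. The fallback sets out from 1 and comes back at 9. A twofold Barbier-type coupling of 1 (2 equiv) with 1,4-dibromobut-2-yne F3 (indium powder, THF) gives the dienediol as a mixture of racemic and meso diastereomers F4. Sharpless kinetic resolution (Ti(OiPr)4, L-(+)-diisopropyl tartrate, t-BuOOH, 4 Å sieves, CH2Cl2, −20 °C) epoxidises every molecule that holds an (S)-carbinol and leaves (R,R)-9. The price is that at most about a quarter of F4 can be recovered.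

**Step 3.** Aggregation of the zinc alkoxide–alkynylide 6 may slow the addition and lower the enantioselectivity. The fallback sets out from 5 and comes back at 7. 5 is silylated (TBSCl, imidazole, DMF) to the (S)-tert-butyldimethylsilyl ether F5. The same alkynylation of 1, with one equivalent less ZnMe2, gives the (1R,4R)-mono(silyl ether) F6, and Bu4NF in THF gives 7.

**Step 12.** Over-reduction by hydrogenolysis of the benzylic C7–O bonds is the risk, because the freed 4-hydroxybenzylic alcohols are the most activated. The fallback sets out from 17 and comes back at 19. Hydrogenolysis is run on 17 (H2, Pd/C, EtOAc), where bulky silyl groups shield both benzylic oxygens, to give the (3R,4R)-bis(silyl ether) bisphenol F7. The silyl groups are then removed with pyridine-buffered HF·pyridine in THF at 0 °C.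

**Step 9.** Incomplete discrimination between primary and secondary silyl ethers, or silyl migration from O7 to O9, would give mixtures that later close the wrong ring. The fallback sets out from 14 and comes back at 16. The primary hydroxyls of 14 are acylated selectively (pivaloyl chloride, pyridine, CH2Cl2, 0 °C) to the 9,9'-dipivalate F8. The secondary hydroxyls are silylated (TBSOTf, 2,6-lutidine) to F9, and the pivalates are removed reductively (iBu2AlH, CH2Cl2, −78 °C) to give 16.

## Further compounds

F1 | step 6 | (1R,4R)-1,4-bis[4-(benzyloxy)-3-methoxyphenyl]-2,3-dimethylidenebutane-1,4-diyl bis(tert-butyldimethylsilyl) ether | COc1cc([C@@H](O[Si](C)(C)C(C)(C)C)C(=C)C(=C)[C@H](O[Si](C)(C)C(C)(C)C)c2ccc(OCc3ccccc3)c(OC)c2)ccc1OCc1ccccc1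
F2 | step 6 | bis(catecholboronate) from F1, boron on C9 and C9', configuration as in 16 | COc1cc([C@@H](O[Si](C)(C)C(C)(C)C)[C@@H](CB2Oc3ccccc3O2)[C@H](CB2Oc3ccccc3O2)[C@H](O[Si](C)(C)C(C)(C)C)c2ccc(OCc3ccccc3)c(OC)c2)ccc1OCc1ccccc1
F3 | step 4 | 1,4-dibromobut-2-yne | BrCC#CCBr
F4 | step 4 | 1,4-bis[4-(benzyloxy)-3-methoxyphenyl]-2,3-dimethylidenebutane-1,4-diol, mixture of racemic and meso diastereomers | COc1cc(C(O)C(=C)C(=C)C(O)c2ccc(OCc3ccccc3)c(OC)c2)ccc1OCc1ccccc1
F5 | step 3 | (S)-{1-[4-(benzyloxy)-3-methoxyphenyl]prop-2-yn-1-yloxy}(tert-butyl)dimethylsilane | COc1cc([C@@H](O[Si](C)(C)C(C)(C)C)C#C)ccc1OCc1ccccc1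
F6 | step 3 | (1R,4R)-1,4-bis[4-(benzyloxy)-3-methoxyphenyl]-4-(tert-butyldimethylsilyloxy)but-2-yn-1-ol | COc1cc([C@@H](O[Si](C)(C)C(C)(C)C)C#C[C@H](O)c2ccc(OCc3ccccc3)c(OC)c2)ccc1OCc1ccccc1
F7 | step 12 | (3R,4R)-3,4-bis[(S)-(4-hydroxy-3-methoxyphenyl)(tert-butyldimethylsilyloxy)methyl]oxolane | COc1cc([C@@H](O[Si](C)(C)C(C)(C)C)[C@H]2COC[C@@H]2[C@H](O[Si](C)(C)C(C)(C)C)c2ccc(O)c(OC)c2)ccc1O
F8 | step 9 | 9,9'-dipivalate of 14 (1S,2R,3R,4S) | COc1cc([C@@H](O)[C@@H](COC(=O)C(C)(C)C)[C@H](COC(=O)C(C)(C)C)[C@H](O)c2ccc(OCc3ccccc3)c(OC)c2)ccc1OCc1ccccc1
F9 | step 9 | 7,7'-bis(tert-butyldimethylsilyl) ether of F8 | COc1cc([C@@H](O[Si](C)(C)C(C)(C)C)[C@@H](COC(=O)C(C)(C)C)[C@H](COC(=O)C(C)(C)C)[C@H](O[Si](C)(C)C(C)(C)C)c2ccc(OCc3ccccc3)c(OC)c2)ccc1OCc1ccccc1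
A1 | alternative 1 | (E)-but-2-enedioyl bis[(2S)-bornane-10,2-sultam] | O=C(/C=C/C(=O)N1[C@H]2C[C@@H]3CC[C@@]2(CS1(=O)=O)C3(C)C)N1[C@H]2C[C@@H]3CC[C@@]2(CS1(=O)=O)C3(C)C
A2 | alternative 1 | chloromethyl (trimethylsilyl)methyl ether | ClCOC[Si](C)(C)C
A3 | alternative 1 | formaldehyde O-methylide (unsubstituted carbonyl ylide) | [CH2-][O+]=C
A4 | alternative 1 | (3R,4R)-oxolane-3,4-dicarbonyl bis[(2S)-bornane-10,2-sultam] | O=C(N1[C@H]2C[C@@H]3CC[C@@]2(CS1(=O)=O)C3(C)C)[C@H]4COC[C@@H]4C(=O)N1[C@H]2C[C@@H]3CC[C@@]2(CS1(=O)=O)C3(C)C
A5 | alternative 2 | (3S,4S)-3,4-bis{[3-methoxy-4-(triisopropylsilyloxy)phenyl]methoxy}oxolane | COc1cc(CO[C@H]2COC[C@@H]2OCc2ccc(O[Si](C(C)C)(C(C)C)C(C)C)c(OC)c2)ccc1O[Si](C(C)C)(C(C)C)C(C)C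
A6 | alternative 2 | 4,4'-bis(triisopropylsilyl) ether of 19 (7S,7'S,8R,8'R) | COc1cc([C@@H](O)[C@H]2COC[C@@H]2[C@H](O)c3ccc(O[Si](C(C)C)(C(C)C)C(C)C)c(OC)c3)ccc1O[Si](C(C)C)(C(C)C)C(C)C
A7 | alternative 3 | (1S,2R,E)-2-[(methoxymethoxy)methyl]-1,4-bis[3-methoxy-4-(tosyloxy)phenyl]but-3-en-1-yl acetate | COCOC[C@@H](/C=C/c1ccc(OS(=O)(=O)c2ccc(C)cc2)c(OC)c1)[C@H](OC(C)=O)c1ccc(OS(=O)(=O)c2ccc(C)cc2)c(OC)c1
A8 | alternative 3 | 7-O-trifluoroacetyl-7'-O-acetyl-4,4'-di-O-tosyl derivative of 19 (7S,7'S,8R,8'R) | COc1cc([C@@H](OC(=O)C(F)(F)F)[C@H]2COC[C@@H]2[C@H](OC(C)=O)c2ccc(OS(=O)(=O)c3ccc(C)cc3)c(OC)c2)ccc1OS(=O)(=O)c1ccc(C)cc1
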